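**Retrosynthetic overview**

1. Target 17 ⇐ tris-MOM ether 16 (acid deprotection). 16 ⇐ chromone 14 + arylboronic acid 15 by rhodium-catalysed asymmetric 1,4-arylation: ring B and the C2 stereocentre arrive together as the flat 4-pyranone ring C is de-aromatised.
2. Key disconnection: O1–C2 and C4–C4a of ring C, cut together. 14 ⇐ iodophenol 8 (after metalation a C4a,O1-dianion) + 3-ethoxyacryloyl Weinreb amide 10 (C4 acyl carbon and C2 β-carbon as a 1,3-dielectrophile), joined in one anionic [3+3] annulation at the chromone oxidation level.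
3. Enabling feature: in ring A, O1 (on C8a) lies para to the geranyl-bearing C6, its two ortho carbons (C4a and C8) are equivalent, and O5 and O7 carry the same protecting group. Annulation across the only free hydroxyl and either ortho carbon can therefore give only the 6-geranyl, never the 8-geranyl, skeleton. C4 and C2 are 1,3-related like the two electrophilic carbons of a β-alkoxyacrylate.
4. 8 ⇐ phenol 7 (iodination) ⇐ 5 by iridium-catalysed C–H borylation/oxidation para to the geranyl group ⇐ resorcinol bis-MOM ether 2 by directed ortho-lithiation and geranylation.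
5. Ring order: ring A is bought (resorcinol), ring C is closed in step 6, ring B is attached in step 7.

Key step: step 6

Remark on the chemistry: the (S)-bisphosphine of step 7 is assumed to deliver the aryl group to the same enone face as in the rhodium-catalysed arylation of 2-cyclohexenone, which corresponds to (2S) here; if the sense were opposite, the (R)-ligand would be used with no other change. (S)-MeO-F12-BIPHEP = (S)-2,2'-bis[bis(3,4,5-trifluorophenyl)phosphino]-6,6'-dimethoxy-1,1'-biphenyl.

**Route**

Step 1
Reactants: 1 resorcinol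
Product: 2 1,3-bis(methoxymethoxy)benzene
Conditions: NaH, MOMCl, DMF, 0 °C → rt
Reagents that add atoms: chloromethyl methyl ether, COCCl
Why: Double Williamson-type O-alkylation of the bis-phenoxide installs two MOM acetals, which later direct lithiation and are removed by mild acid.

Step 2
Reactants: 2 1,3-bis(methoxymethoxy)benzene; 3 geranyl bromide [(2E)-1-bromo-3,7-dimethylocta-2,6-diene]
Product: 5 2-[(2E)-3,7-dimethylocta-2,6-dien-1-yl]-1,3-bis(methoxymethoxy)benzene, via the aryllithium 4 (not isolated)
Conditions: n-BuLi, THF, 0 °C; CuI (10 mol %), then 3, −78 °C → rt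
Reagents that add atoms: none
Why: Directed ortho-metalation puts lithium on the carbon between the two OMOM groups, and copper-catalysed SN2 allylation of 4 with the primary allylic bromide should keep the E-alkene.

Step 3
Reactants: 5 2-[(2E)-3,7-dimethylocta-2,6-dien-1-yl]-1,3-bis(methoxymethoxy)benzene
Product: 7 4-[(2E)-3,7-dimethylocta-2,6-dien-1-yl]-3,5-bis(methoxymethoxy)phenol, via the pinacol boronate 6 (not isolated)
Conditions: [Ir(OMe)(cod)]2 (1.5 mol %), 4,4'-di-tert-butyl-2,2'-bipyridine (3 mol %), B2pin2, THF, 65 °C; then H2O2, NaOH, THF/H2O, 0 °C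
Reagents that add atoms: hydrogen peroxide, OO; bis(pinacolato)diboron, CC1(C)OB(OC1(C)C)B1OC(C)(C)C(C)(C)O1 (its boron and pinacol unit stay only in intermediate 6)
Why: Sterically controlled iridium-catalysed arene C–H borylation should go to the only ring C–H without an ortho substituent (para to geranyl), and alkaline peroxide oxidation of the C–B bond gives the phenol without touching the unactivated trisubstituted alkenes.

Step 4
Reactants: 7 4-[(2E)-3,7-dimethylocta-2,6-dien-1-yl]-3,5-bis(methoxymethoxy)phenol
Product: 8 4-[(2E)-3,7-dimethylocta-2,6-dien-1-yl]-2-iodo-3,5-bis(methoxymethoxy)phenol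
Conditions: NIS (1.0 equiv), CH2Cl2, −40 °C, dark
Reagents that add atoms: N-iodosuccinimide, O=C1CCC(=O)N1I
Why: Electrophilic aromatic iodination of the strongly activated phenol occurs ortho to OH (para position blocked, both ortho sites equivalent) and should be much faster than iodonium attack on the alkenes at −40 °C; the first iodine slows a second substitution.

Step 5
Reactants: 9 (2E)-3-ethoxyprop-2-enoyl chloride
Product: 10 (2E)-3-ethoxy-N-methoxy-N-methylprop-2-enamide
Conditions: MeNH(OMe)·HCl, pyridine, CH2Cl2, 0 °C → rt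
Reagents that add atoms: N,O-dimethylhydroxylamine hydrochloride, CNOC.Cl
Why: Acyl substitution of the acid chloride by N,O-dimethylhydroxylamine (Schotten–Baumann-type amidation) gives the Weinreb amide with the E-enol ether unchanged.

Step 6
Reactants: 8 4-[(2E)-3,7-dimethylocta-2,6-dien-1-yl]-2-iodo-3,5-bis(methoxymethoxy)phenol; 10 (2E)-3-ethoxy-N-methoxy-N-methylprop-2-enamide
Product: 14 6-[(2E)-3,7-dimethylocta-2,6-dien-1-yl]-5,7-bis(methoxymethoxy)-4H-chromen-4-one, via the dilithio phenolate 11 (not isolated), via the tetrahedral adduct 12 (not isolated), via the hydroxy enone 13 (not isolated)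
Conditions: n-BuLi (2.1 equiv), THF, −78 °C; 10, −78 → 0 °C; then AcOH (excess), 0 → 45 °C
Reagents that add atoms: none
Why: n-BuLi removes the phenolic proton and exchanges iodine for lithium to give the C,O-dianion 11, whose aryl carbanion (future C4a) adds to the amide carbonyl (future C4) to give the chelated tetrahedral adduct 12, which cannot over-add; acetic acid collapses 12 to the 2-hydroxyaryl β-ethoxyvinyl ketone 13, whose free phenol oxygen (O1) adds to the β-carbon (future C2) with loss of ethanol. The closest known reaction types are the Weinreb ketone synthesis with dilithiated 2-halophenols and the acid-induced cyclisation of 2-hydroxyaryl β-alkoxy- or β-aminovinyl ketones to chromones, here run as one anionic [3+3] annulation. Ring C closes by a 6-endo-trig oxa-Michael addition made irreversible by E1cB-type loss of ethanol, which gives the flat 4-pyranone. No stereocentre is formed, since C2 stays trigonal until step 7. The step needs carbonyl addition to win over α-metalation or β-attack on 10, which the hard aryllithium, the chelating N-methoxy-N-methylamide and −78 °C should favour, and it needs closure through O1 rather than O5. The latter is secured by the substrate: O1 is the only free hydroxyl next to the new ketone (O5 and O7 stay MOM-protected in acetic acid), so the geranyl group can only end up at C6.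

Step 7
Reactants: 14 6-[(2E)-3,7-dimethylocta-2,6-dien-1-yl]-5,7-bis(methoxymethoxy)-4H-chromen-4-one; 15 [4-(methoxymethoxy)phenyl]boronic acid
Product: 16 (2S)-6-[(2E)-3,7-dimethylocta-2,6-dien-1-yl]-5,7-bis(methoxymethoxy)-2-[4-(methoxymethoxy)phenyl]-2,3-dihydro-4H-chromen-4-one
Conditions: [RhCl(C2H4)2]2 (2.5 mol %), (S)-MeO-F12-BIPHEP (5.5 mol %), KOH (10 mol %), toluene/H2O (10:1), 40 °C
Reagents that add atoms: none
Why: Rhodium-catalysed asymmetric 1,4-addition of an arylboronic acid to the chromone (Hayashi–Miyaura reaction): the aryl-rhodium species held by the chiral bisphosphine adds across C2=C3 on one face, which should set C2 as S under catalyst control, and protonolysis of the rhodium enolate leaves the de-aromatised chromanone with the isolated alkenes and MOM ethers untouched.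

Step 8
Reactants: 16 (2S)-6-[(2E)-3,7-dimethylocta-2,6-dien-1-yl]-5,7-bis(methoxymethoxy)-2-[4-(methoxymethoxy)phenyl]-2,3-dihydro-4H-chromen-4-one
Product: 17 Bonannione A
Conditions: HCl (1.25 M in MeOH), MeOH/THF, 25 °C
Reagents that add atoms: none
Why: Acid-catalysed acetal exchange with methanol should remove all three MOM groups as dimethoxymethane under conditions too mild to ionise the C2–O1 bond or to cyclise the geranyl chain onto a neighbouring hydroxyl, so C2 keeps its configuration.

**Compound list**

1 | resorcinol (benzene-1,3-diol) | Oc1cccc(O)c1 | starting material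
2 | 1,3-bis(methoxymethoxy)benzene | COCOc1cccc(OCOC)c1 | intermediate
3 | geranyl bromide, (2E)-1-bromo-3,7-dimethylocta-2,6-diene | CC(C)=CCC/C(C)=C/CBr | starting material
4 | [2,6-bis(methoxymethoxy)phenyl]lithium | [Li]c1c(OCOC)cccc1OCOC | intermediate
5 | 2-[(2E)-3,7-dimethylocta-2,6-dien-1-yl]-1,3-bis(methoxymethoxy)benzene | CC(C)=CCC/C(C)=C/Cc1c(OCOC)cccc1OCOC | intermediate
6 | 2-{4-[(2E)-3,7-dimethylocta-2,6-dien-1-yl]-3,5-bis(methoxymethoxy)phenyl}-4,4,5,5-tetramethyl-1,3,2-dioxaborolane | CC(C)=CCC/C(C)=C/Cc1c(OCOC)cc(cc1OCOC)B2OC(C)(C)C(C)(C)O2 | intermediate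
7 | 4-[(2E)-3,7-dimethylocta-2,6-dien-1-yl]-3,5-bis(methoxymethoxy)phenol | CC(C)=CCC/C(C)=C/Cc1c(OCOC)cc(O)cc1OCOC | intermediate
8 | 4-[(2E)-3,7-dimethylocta-2,6-dien-1-yl]-2-iodo-3,5-bis(methoxymethoxy)phenol | CC(C)=CCC/C(C)=C/Cc1c(OCOC)cc(O)c(I)c1OCOC | intermediate
9 | (2E)-3-ethoxyprop-2-enoyl chloride | CCO/C=C/C(=O)Cl | starting material
10 | (2E)-3-ethoxy-N-methoxy-N-methylprop-2-enamide | CCO/C=C/C(=O)N(C)OC | intermediate
11 | lithium 4-[(2E)-3,7-dimethylocta-2,6-dien-1-yl]-2-lithio-3,5-bis(methoxymethoxy)phenolate | CC(C)=CCC/C(C)=C/Cc1c(OCOC)cc(O[Li])c([Li])c1OCOC | intermediate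
12 | dilithium (2E)-1-{3-[(2E)-3,7-dimethylocta-2,6-dien-1-yl]-2,4-bis(methoxymethoxy)-6-oxidophenyl}-3-ethoxy-1-[methoxy(methyl)amino]prop-2-en-1-olate (tetrahedral adduct, carbinol carbon racemic) | CC(C)=CCC/C(C)=C/Cc1c(OCOC)cc(O[Li])c(C(O[Li])(/C=C/OCC)N(C)OC)c1OCOC | intermediate
13 | (2E)-1-{3-[(2E)-3,7-dimethylocta-2,6-dien-1-yl]-6-hydroxy-2,4-bis(methoxymethoxy)phenyl}-3-ethoxyprop-2-en-1-one | CC(C)=CCC/C(C)=C/Cc1c(OCOC)cc(O)c(C(=O)/C=C/OCC)c1OCOC | intermediate
14 | 6-[(2E)-3,7-dimethylocta-2,6-dien-1-yl]-5,7-bis(methoxymethoxy)-4H-chromen-4-one | CC(C)=CCC/C(C)=C/Cc1c(OCOC)cc2occc(=O)c2c1OCOC | intermediate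
15 | [4-(methoxymethoxy)phenyl]boronic acid | COCOc1ccc(B(O)O)cc1 | starting material
16 | (2S)-6-[(2E)-3,7-dimethylocta-2,6-dien-1-yl]-5,7-bis(methoxymethoxy)-2-[4-(methoxymethoxy)phenyl]-2,3-dihydro-4H-chromen-4-one | CC(C)=CCC/C(C)=C/Cc1c(OCOC)cc2c(c1OCOC)C(=O)C[C@@H](c1ccc(OCOC)cc1)O2 | intermediate
17 | Bonannione A, (2S)-6-[(2E)-3,7-dimethylocta-2,6-dien-1-yl]-5,7-dihydroxy-2-(4-hydroxyphenyl)-2,3-dihydro-4H-chromen-4-one | CC(C)=CCC/C(C)=C/Cc1c(O)cc2c(c1O)C(=O)C[C@@H](c1ccc(O)cc1)O2 | target

**Step count and risks**

Total step count: 8. Longest linear sequence: 7 (steps 1, 2, 3, 4, 6, 7, 8); step 5 is a one-step branch.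

The three steps most likely to fail:

Step 7. Carbometalation of the electron-rich, peri-alkoxylated chromone may be slow with the chiral catalyst, so that protodeboronation of 15 outruns addition, or the facial discrimination may be poor. The fallback replaces asymmetric induction by resolution. It sets out from 14: arylation with 15 under the far more active ligand-free [Rh(OH)(cod)]2 (dioxane/H2O, 60 °C) should give the racemic flavanone rac-6-[(2E)-3,7-dimethylocta-2,6-dien-1-yl]-5,7-bis(methoxymethoxy)-2-[4-(methoxymethoxy)phenyl]-2,3-dihydro-4H-chromen-4-one F1. Kinetic resolution of F1 by asymmetric transfer hydrogenation (RuCl(p-cymene)[(R,R)-TsDPEN], HCO2H/Et3N, EtOAc, rt, stopped near half conversion) is expected to reduce the (2R)-ketone to the cis-alcohol (2R,4R)-6-[(2E)-3,7-dimethylocta-2,6-dien-1-yl]-5,7-bis(methoxymethoxy)-2-[4-(methoxymethoxy)phenyl]chroman-4-ol F2, which is removed by chromatography. The unreduced (S)-ketone is 16, where the fallback comes back to the route.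

Step 6. Proton transfer from the vinylic α-C–H of 10 to the hindered aryllithium, or attack at the β-carbon with loss of ethoxide, may compete with addition to the amide carbonyl and return 7 after work-up. The fallback builds the same ring stepwise from a C2 and a C1 unit. It sets out from 8: the dianion 11 is acetylated with N-methoxy-N-methylacetamide (THF, −78 → 0 °C) to 1-{3-[(2E)-3,7-dimethylocta-2,6-dien-1-yl]-6-hydroxy-2,4-bis(methoxymethoxy)phenyl}ethan-1-one F3. Condensation with N,N-dimethylformamide dimethyl acetal (toluene, 90 °C) gives the enaminone (2E)-3-(dimethylamino)-1-{3-[(2E)-3,7-dimethylocta-2,6-dien-1-yl]-6-hydroxy-2,4-bis(methoxymethoxy)phenyl}prop-2-en-1-one F4, which closes with loss of dimethylamine (AcOH, 60 °C) to 14, where it comes back to the route.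

Step 4. Iodonium may attack the geranyl double bonds with participation of a neighbouring MOM oxygen, or a second iodination may occur. The fallback avoids electrophilic halogen altogether. It sets out from 7: double deprotonation (n-BuLi 2.2 equiv, TMEDA, THF, 0 °C), with ring lithiation directed jointly by the lithium phenoxide and the adjacent OMOM group, should give the dianion 11 directly. It comes back to the route at 11, inside step 6, and makes no new compound.

**Further compounds**

F1 | step 7 | rac-6-[(2E)-3,7-dimethylocta-2,6-dien-1-yl]-5,7-bis(methoxymethoxy)-2-[4-(methoxymethoxy)phenyl]-2,3-dihydro-4H-chromen-4-one | CC(C)=CCC/C(C)=C/Cc1c(OCOC)cc2c(c1OCOC)C(=O)CC(c1ccc(OCOC)cc1)O2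
F2 | step 7 | (2R,4R)-6-[(2E)-3,7-dimethylocta-2,6-dien-1-yl]-5,7-bis(methoxymethoxy)-2-[4-(methoxymethoxy)phenyl]chroman-4-ol | CC(C)=CCC/C(C)=C/Cc1c(OCOC)cc2c(c1OCOC)[C@H](O)C[C@H](c1ccc(OCOC)cc1)O2
F3 | step 6 | 1-{3-[(2E)-3,7-dimethylocta-2,6-dien-1-yl]-6-hydroxy-2,4-bis(methoxymethoxy)phenyl}ethan-1-one | CC(C)=CCC/C(C)=C/Cc1c(OCOC)cc(O)c(C(C)=O)c1OCOC
F4 | step 6 | (2E)-3-(dimethylamino)-1-{3-[(2E)-3,7-dimethylocta-2,6-dien-1-yl]-6-hydroxy-2,4-bis(methoxymethoxy)phenyl}prop-2-en-1-one | CC(C)=CCC/C(C)=C/Cc1c(OCOC)cc(O)c(C(=O)/C=C/N(C)C)c1OCOC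
F0 | step 4 | none | none
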